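**Plan**
- Retrosynthesis: the two phenols come from benzyl ethers and the CH2OMe group from a carboxyl carbon; the skeleton is then cut at two bonds of ring A, C1'–CH (the bridge to isocoumarin C5) and C2'–C (the future CH2OMe carbon).
- Enabling feature: on ring A the carbon substituents at C1' and C2' are neighbours and C1' lies beside the C6' methoxyl. This is the pattern a 3-methoxybenzyne (triple bond C1'≡C2') gives when a carbon nucleophile enters at the carbon remote from OMe and a carbon electrophile at the carbon next to it.
- Forward: an ortho-silylaryl triflate (from 5-methoxyresorcinol) and a 3-methylisocoumarin-5-carbaldehyde (from methyl orsellinate, pyranone ring closed by enol lactonisation) are joined with tert-butyl isocyanide, which closes a temporary iminoisobenzofuran ring.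
- That ring is then taken apart: imidate hydrolysis, ionic hydrogenolysis of the benzylic C–O bond, borane reduction, O-methylation, debenzylation.
- Stereochemistry: the target is achiral; the one stereocentre made in the coupling is racemic and is erased when its C–O bond is reduced.

Key step: step 13

Remark: ring A atoms are primed (C1' carries the bridging CH2, C2' the CH2OMe, C4' the OH, C6' the OMe) and the isocoumarin keeps its own numbering. The imine geometry drawn for 20 (Z) is immaterial because the C=N bond is hydrolysed in step 14.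

**Route**

Step 1
Reactants: 1 5-methoxyresorcinol
Product: 2 3-methoxy-5-(triisopropylsilyloxy)phenol
Conditions: TIPSCl (1.0 equiv), imidazole, DMF, 0 °C to rt
Reagents that add atoms: triisopropylsilyl chloride, CC(C)[Si](Cl)(C(C)C)C(C)C
Why: O-silylation of one of two equivalent phenols with a single equivalent of a bulky chlorosilane should give mainly the mono-ether, separable from diol and bis-ether, which can be recycled.

Step 2
Reactants: 2 3-methoxy-5-(triisopropylsilyloxy)phenol
Product: 3 3-methoxy-5-(triisopropylsilyloxy)phenyl N-isopropylcarbamate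
Conditions: iPrNCO, Et3N (cat.), CH2Cl2, rt
Reagents that add atoms: isopropyl isocyanate, CC(C)N=C=O
Why: amine-catalysed addition of the phenol to the isocyanate (carbamoylation) installs a strong ortho-directing group that can later be removed under mild base.

Step 3
Reactants: 3 3-methoxy-5-(triisopropylsilyloxy)phenyl N-isopropylcarbamate
Product: 6 3-methoxy-5-(triisopropylsilyloxy)-2-(trimethylsilyl)phenyl N-isopropylcarbamate, via N-silyl carbamate 4 (not isolated), via N-silyl C-silyl carbamate 5 (not isolated)
Conditions: TBSOTf, TMEDA, Et2O, 0 °C to rt; n-BuLi, TMEDA, −78 °C; TMSCl, −78 °C to rt; aq. NaHSO4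
Reagents that add atoms: chlorotrimethylsilane, C[Si](C)(C)Cl; tert-butyldimethylsilyl triflate, CC(C)(C)[Si](C)(C)OS(=O)(=O)C(F)(F)F (its silyl group stays only in 4 and 5)
Why: directed ortho-metalation, in which the N-silylated carbamate and the methoxyl jointly direct lithiation to the carbon between them while the bulky silyl ether shields the other two ring positions; the aryllithium is silylated by TMSCl and the acidic work-up frees the N–H.

Step 4
Reactants: 6 3-methoxy-5-(triisopropylsilyloxy)-2-(trimethylsilyl)phenyl N-isopropylcarbamate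
Product: 7 5-hydroxy-3-methoxy-2-(trimethylsilyl)phenyl N-isopropylcarbamate
Conditions: TBAF, AcOH, THF, 0 °C
Reagents that add atoms: none
Why: fluoride cleavage of the aryl silyl ether (desilylation), buffered with acetic acid so that neither the base-labile carbamate nor the aryl–silicon bond should be touched.

Step 5
Reactants: 7 5-hydroxy-3-methoxy-2-(trimethylsilyl)phenyl N-isopropylcarbamate
Product: 8 5-(benzyloxy)-3-methoxy-2-(trimethylsilyl)phenyl N-isopropylcarbamate
Conditions: BnOH, PPh3, DIAD, THF, 0 °C to rt
Reagents that add atoms: benzyl alcohol, OCc1ccccc1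
Why: Mitsunobu etherification benzylates the phenol under neutral conditions, so the N–H carbamate, which would fragment under basic alkylation, stays intact; the benzyl ether, unlike the silyl ether, will survive fluoride in step 13.

Step 6
Reactants: 8 5-(benzyloxy)-3-methoxy-2-(trimethylsilyl)phenyl N-isopropylcarbamate
Product: 10 5-(benzyloxy)-3-methoxy-2-(trimethylsilyl)phenyl trifluoromethanesulfonate, via silylphenol 9 (not isolated)
Conditions: DBU, Et2NH, MeCN, 40 °C; then PhNTf2, rt
Reagents that add atoms: N-phenylbis(trifluoromethanesulfonimide), O=S(=O)(N(c1ccccc1)S(=O)(=O)C(F)(F)F)C(F)(F)F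
Why: base-induced E1cB fragmentation of the N-monoalkyl carbamate releases the phenoxide and isopropyl isocyanate (trapped by Et2NH as a urea), and the phenoxide is O-triflated in the same flask before carbon-to-oxygen silyl migration can intervene.

Step 7
Reactants: 11 methyl orsellinate
Product: 12 methyl 4-(benzyloxy)-2-hydroxy-6-methylbenzoate
Conditions: BnBr (1.05 equiv), K2CO3, acetone, reflux
Reagents that add atoms: benzyl bromide, BrCc1ccccc1
Why: Williamson etherification should take place at the 4-hydroxyl only, because the 2-hydroxyl is held in a hydrogen bond to the ester and is far less nucleophilic.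

Step 8
Reactants: 12 methyl 4-(benzyloxy)-2-hydroxy-6-methylbenzoate
Product: 13 methyl 4-(benzyloxy)-2-methoxy-6-methylbenzoate
Conditions: MeI, K2CO3, DMF, 40 °C
Reagents that add atoms: iodomethane, CI
Why: Williamson methylation of the remaining chelated phenol proceeds in a dipolar aprotic solvent with excess alkylating agent.

Step 9
Reactants: 13 methyl 4-(benzyloxy)-2-methoxy-6-methylbenzoate
Product: 14 methyl 4-(benzyloxy)-3-bromo-6-methoxy-2-methylbenzoate
Conditions: NBS, MeCN, 0 °C to rt
Reagents that add atoms: N-bromosuccinimide, O=C1CCC(=O)N1Br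
Why: electrophilic aromatic bromination should enter para to the methoxyl and ortho to the benzyloxy group (beside the ring methyl), since the only other free position is flanked by two alkoxy groups and is disfavoured as in resorcinol diethers.

Step 10
Reactants: 14 methyl 4-(benzyloxy)-3-bromo-6-methoxy-2-methylbenzoate
Product: 15 methyl 4-(benzyloxy)-3-bromo-6-methoxy-2-(2-oxopropyl)benzoate
Conditions: LiN(iPr)2 (1.2 equiv), THF, −78 °C; MeC(O)N(OMe)Me; aq. NH4Cl
Reagents that add atoms: N-methoxy-N-methylacetamide, CC(=O)N(C)OC
Why: lateral lithiation of the ortho-toluate gives a benzylic anion that is acylated once by the Weinreb amide (stable chelated adduct until work-up); the bromide has no ortho hydrogen, so neither aryne formation nor halogen migration can compete.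

Step 11
Reactants: 15 methyl 4-(benzyloxy)-3-bromo-6-methoxy-2-(2-oxopropyl)benzoate
Product: 16 6-(benzyloxy)-5-bromo-8-methoxy-3-methyl-1H-isochromen-1-one
Conditions: p-TsOH·H2O (cat.), toluene, reflux
Reagents that add atoms: none
Why: acid-catalysed enol lactonisation, in which the ketone enol attacks the neighbouring ester (6-exo-trig) and methanol is lost, closes the pyranone ring as the conjugated 3-methylisocoumarin.

Step 12
Reactants: 16 6-(benzyloxy)-5-bromo-8-methoxy-3-methyl-1H-isochromen-1-one
Product: 17 6-(benzyloxy)-8-methoxy-3-methyl-1-oxo-1H-isochromene-5-carbaldehyde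
Conditions: Pd(OAc)2 (cat.), n-BuP(1-Ad)2, CO/H2 (1:1, 5 bar), TMEDA, toluene, 100 °C
Reagents that add atoms: carbon monoxide, [C-]#[O+]
Why: palladium-catalysed reductive carbonylation (formylation) of the aryl bromide proceeds by oxidative addition to zerovalent palladium, CO insertion and hydrogenolysis of the acyl complex; the bulky electron-rich phosphine is chosen for the hindered C–Br bond, and a homogeneous catalyst should leave benzyl ether and enol lactone alone.

Step 13
Reactants: 10 5-(benzyloxy)-3-methoxy-2-(trimethylsilyl)phenyl trifluoromethanesulfonate; 17 6-(benzyloxy)-8-methoxy-3-methyl-1-oxo-1H-isochromene-5-carbaldehyde; 18 tert-butyl isocyanide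
Product: 20 racemic (Z)-N-tert-butyl-6-(benzyloxy)-3-[6-(benzyloxy)-8-methoxy-3-methyl-1-oxo-1H-isochromen-5-yl]-4-methoxyisobenzofuran-1(3H)-imine, via aryne 19 (not isolated)
Conditions: KF, 18-crown-6, THF, 0 °C to rt; 10 (1.5 equiv) and 18 (2 equiv) in excess over 17
Reagents that add atoms: none
Why: Fluoride attack on silicon of 10 expels triflate and gives aryne 19; the isocyanide carbon of 18 adds to the aryne carbon remote from the methoxyl, the aryl anion thus formed beside the methoxyl adds to the formyl group of 17, and the alkoxide closes onto the nitrilium carbon. The closest known reaction type is the three-component coupling of arynes, isocyanides and aldehydes to N-substituted iminoisobenzofurans. The five-membered ring closes in a 5-exo-dig mode by attack of oxygen on the nitrilium carbon. The new benzylic stereocentre forms without control as a racemate, which is of no consequence because step 15 turns it into a methylene group. The step needs regioselective attack on the unsymmetrical aryne, secured by the inductively withdrawing methoxyl next to the triple bond, which directs the nucleophile to the distal carbon and the negative charge to the proximal one; it also needs the aldehyde to be taken in preference to the lactone carbonyl, which its higher electrophilicity should ensure.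

Step 14
Reactants: 20 racemic (Z)-N-tert-butyl-6-(benzyloxy)-3-[6-(benzyloxy)-8-methoxy-3-methyl-1-oxo-1H-isochromen-5-yl]-4-methoxyisobenzofuran-1(3H)-imine
Product: 21 racemic 6-(benzyloxy)-3-[6-(benzyloxy)-8-methoxy-3-methyl-1-oxo-1H-isochromen-5-yl]-4-methoxyisobenzofuran-1(3H)-one
Conditions: 1 M aq. HCl, THF, rt
Reagents that add atoms: water, O
Why: acid hydrolysis of the cyclic imidate, in which the protonated C=N takes up water and the tetrahedral intermediate expels the more basic tert-butylamine, leaves the phthalide lactone.

Step 15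
Reactants: 21 racemic 6-(benzyloxy)-3-[6-(benzyloxy)-8-methoxy-3-methyl-1-oxo-1H-isochromen-5-yl]-4-methoxyisobenzofuran-1(3H)-one
Product: 22 5-(benzyloxy)-2-{[6-(benzyloxy)-8-methoxy-3-methyl-1-oxo-1H-isochromen-5-yl]methyl}-3-methoxybenzoic acid
Conditions: Et3SiH, TFA, CH2Cl2, 0 °C to rt
Reagents that add atoms: none
Why: ionic hydrogenolysis, in which the protonated lactone ionises to a diarylmethyl cation stabilised by ortho- and para-alkoxy groups on both rings and this takes hydride from the silane; dilute acid at low temperature should spare the benzyl ethers, and the stereocentre disappears.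

Step 16
Reactants: 22 5-(benzyloxy)-2-{[6-(benzyloxy)-8-methoxy-3-methyl-1-oxo-1H-isochromen-5-yl]methyl}-3-methoxybenzoic acid
Product: 23 6-(benzyloxy)-5-{[4-(benzyloxy)-2-(hydroxymethyl)-6-methoxyphenyl]methyl}-8-methoxy-3-methyl-1H-isochromen-1-one
Conditions: BH3·THF, THF, 0 °C to rt
Reagents that add atoms: none
Why: chemoselective borane reduction, in which the carboxylic acid is reduced through its acyloxyborane much faster than the isocoumarin lactone or its electron-poor enol-ester double bond can react.

Step 17
Reactants: 23 6-(benzyloxy)-5-{[4-(benzyloxy)-2-(hydroxymethyl)-6-methoxyphenyl]methyl}-8-methoxy-3-methyl-1H-isochromen-1-one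
Product: 24 6-(benzyloxy)-5-{[4-(benzyloxy)-2-methoxy-6-(methoxymethyl)phenyl]methyl}-8-methoxy-3-methyl-1H-isochromen-1-one
Conditions: MeI (excess), Ag2O, MeCN, 40 °C, dark
Reagents that add atoms: iodomethane, CI
Why: Purdie methylation etherifies the primary benzylic alcohol without generating a free alkoxide, so the lactone should not be opened.

Step 18
Reactants: 24 6-(benzyloxy)-5-{[4-(benzyloxy)-2-methoxy-6-(methoxymethyl)phenyl]methyl}-8-methoxy-3-methyl-1H-isochromen-1-one
Product: 25 6-hydroxy-5-{[4-hydroxy-2-methoxy-6-(methoxymethyl)phenyl]methyl}-8-methoxy-3-methyl-1H-isochromen-1-one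
Conditions: H2 (1 atm), 10% Pd/C, EtOAc, rt, stopped after uptake of two equivalents
Reagents that add atoms: none
Why: catalytic hydrogenolysis cleaves aryl benzyl ethers much faster than it saturates the trisubstituted enol-lactone double bond or cleaves the benzylic C–OMe bond, so both phenols should be freed selectively.

**Compound list**
1 | 5-methoxyresorcinol | COc1cc(O)cc(O)c1 | starting material
2 | 3-methoxy-5-(triisopropylsilyloxy)phenol | COc1cc(O)cc(O[Si](C(C)C)(C(C)C)C(C)C)c1 | intermediate
3 | 3-methoxy-5-(triisopropylsilyloxy)phenyl N-isopropylcarbamate | COc1cc(OC(=O)NC(C)C)cc(O[Si](C(C)C)(C(C)C)C(C)C)c1 | intermediate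
4 | 3-methoxy-5-(triisopropylsilyloxy)phenyl N-(tert-butyldimethylsilyl)-N-isopropylcarbamate | COc1cc(OC(=O)N(C(C)C)[Si](C)(C)C(C)(C)C)cc(O[Si](C(C)C)(C(C)C)C(C)C)c1 | intermediate
5 | 3-methoxy-5-(triisopropylsilyloxy)-2-(trimethylsilyl)phenyl N-(tert-butyldimethylsilyl)-N-isopropylcarbamate | COc1cc(O[Si](C(C)C)(C(C)C)C(C)C)cc(OC(=O)N(C(C)C)[Si](C)(C)C(C)(C)C)c1[Si](C)(C)C | intermediate
6 | 3-methoxy-5-(triisopropylsilyloxy)-2-(trimethylsilyl)phenyl N-isopropylcarbamate | COc1cc(O[Si](C(C)C)(C(C)C)C(C)C)cc(OC(=O)NC(C)C)c1[Si](C)(C)C | intermediate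
7 | 5-hydroxy-3-methoxy-2-(trimethylsilyl)phenyl N-isopropylcarbamate | COc1cc(O)cc(OC(=O)NC(C)C)c1[Si](C)(C)C | intermediate
8 | 5-(benzyloxy)-3-methoxy-2-(trimethylsilyl)phenyl N-isopropylcarbamate | COc1cc(OCc2ccccc2)cc(OC(=O)NC(C)C)c1[Si](C)(C)C | intermediate
9 | 5-(benzyloxy)-3-methoxy-2-(trimethylsilyl)phenol | COc1cc(OCc2ccccc2)cc(O)c1[Si](C)(C)C | intermediate
10 | 5-(benzyloxy)-3-methoxy-2-(trimethylsilyl)phenyl trifluoromethanesulfonate | COc1cc(OCc2ccccc2)cc(OS(=O)(=O)C(F)(F)F)c1[Si](C)(C)C | intermediate
11 | methyl orsellinate (methyl 2,4-dihydroxy-6-methylbenzoate) | COC(=O)c1c(C)cc(O)cc1O | starting material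
12 | methyl 4-(benzyloxy)-2-hydroxy-6-methylbenzoate | COC(=O)c1c(C)cc(OCc2ccccc2)cc1O | intermediate
13 | methyl 4-(benzyloxy)-2-methoxy-6-methylbenzoate | COC(=O)c1c(C)cc(OCc2ccccc2)cc1OC | intermediate
14 | methyl 4-(benzyloxy)-3-bromo-6-methoxy-2-methylbenzoate | COC(=O)c1c(C)c(Br)c(OCc2ccccc2)cc1OC | intermediate
15 | methyl 4-(benzyloxy)-3-bromo-6-methoxy-2-(2-oxopropyl)benzoate | COC(=O)c1c(CC(C)=O)c(Br)c(OCc2ccccc2)cc1OC | intermediate
16 | 6-(benzyloxy)-5-bromo-8-methoxy-3-methyl-1H-isochromen-1-one | Cc1cc2c(Br)c(OCc3ccccc3)cc(OC)c2c(=O)o1 | intermediate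
17 | 6-(benzyloxy)-8-methoxy-3-methyl-1-oxo-1H-isochromene-5-carbaldehyde | Cc1cc2c(C=O)c(OCc3ccccc3)cc(OC)c2c(=O)o1 | intermediate
18 | tert-butyl isocyanide | CC(C)(C)[N+]#[C-] | starting material
19 | 5-(benzyloxy)-3-methoxybenzyne | COC1=CC(OCc2ccccc2)=CC#C1 | intermediate
20 | racemic (Z)-N-tert-butyl-6-(benzyloxy)-3-[6-(benzyloxy)-8-methoxy-3-methyl-1-oxo-1H-isochromen-5-yl]-4-methoxyisobenzofuran-1(3H)-imine | CC(C)(C)/N=C1\OC(c2c(OCc3ccccc3)cc(OC)c3c(=O)oc(C)cc23)c2c(OC)cc(OCc3ccccc3)cc21 | intermediate
21 | racemic 6-(benzyloxy)-3-[6-(benzyloxy)-8-methoxy-3-methyl-1-oxo-1H-isochromen-5-yl]-4-methoxyisobenzofuran-1(3H)-one | O=C1OC(c2c(OCc3ccccc3)cc(OC)c3c(=O)oc(C)cc23)c2c(OC)cc(OCc3ccccc3)cc21 | intermediate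
22 | 5-(benzyloxy)-2-{[6-(benzyloxy)-8-methoxy-3-methyl-1-oxo-1H-isochromen-5-yl]methyl}-3-methoxybenzoic acid | OC(=O)c1cc(OCc2ccccc2)cc(OC)c1Cc1c(OCc2ccccc2)cc(OC)c2c(=O)oc(C)cc12 | intermediate
23 | 6-(benzyloxy)-5-{[4-(benzyloxy)-2-(hydroxymethyl)-6-methoxyphenyl]methyl}-8-methoxy-3-methyl-1H-isochromen-1-one | OCc1cc(OCc2ccccc2)cc(OC)c1Cc1c(OCc2ccccc2)cc(OC)c2c(=O)oc(C)cc12 | intermediate
24 | 6-(benzyloxy)-5-{[4-(benzyloxy)-2-methoxy-6-(methoxymethyl)phenyl]methyl}-8-methoxy-3-methyl-1H-isochromen-1-one | COCc1cc(OCc2ccccc2)cc(OC)c1Cc1c(OCc2ccccc2)cc(OC)c2c(=O)oc(C)cc12 | intermediate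
25 | 6-hydroxy-5-{[4-hydroxy-2-methoxy-6-(methoxymethyl)phenyl]methyl}-8-methoxy-3-methyl-1H-isochromen-1-one | COCc1cc(O)cc(OC)c1Cc1c(O)cc(OC)c2c(=O)oc(C)cc12 | target

**Step count**
Total: 18 steps. Longest linear sequence: 12 steps (steps 1–6, then 13–18; the branch through steps 7–12 is equally long).

**Steps most likely to fail**

1. Step 13. The aryl anion of the aryne–isocyanide zwitterion is flanked by the methoxyl and the nitrilium carbon, and it must add to a formyl group that is itself flanked by two ortho substituents. If this addition is slow, the short-lived zwitterion would be lost to protonation or to further aryne and isocyanide. The fallback makes the same benzylic C–C bond with a persistent organomagnesium reagent. It sets out from 10: palladium-catalysed methoxycarbonylation of the triflate (Pd(OAc)2, Ph2P(CH2)3PPh2, CO, MeOH, Et3N, DMF, 70 °C) should give methyl 5-(benzyloxy)-3-methoxy-2-(trimethylsilyl)benzoate F1. Ipso-iododesilylation with ICl in CH2Cl2 at 0 °C should then give methyl 5-(benzyloxy)-2-iodo-3-methoxybenzoate F2. Iodine–magnesium exchange with iPrMgCl·LiCl in THF at −40 °C, addition of aldehyde 17 and warming should let the magnesium alkoxide lactonise onto the neighbouring ester. The route is rejoined at phthalide 21, so that steps 13 and 14 are replaced.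

2. Step 12. Oxidative addition and CO insertion at a C–Br bond with two ortho substituents may be sluggish, so that hydrodebromination or catalyst decomposition takes over. The fallback sets out from 16: Stille coupling with Bu3SnCH=CH2 (Pd(PPh3)4, toluene, 100 °C) should give 6-(benzyloxy)-5-ethenyl-8-methoxy-3-methyl-1H-isochromen-1-one F3. Lemieux–Johnson cleavage (OsO4 cat., NaIO4, 2,6-lutidine, dioxane/H2O, rt) of the terminal vinyl group, which is more accessible and more electron-rich than the acyloxy-substituted ring double bond, would then return to the route at aldehyde 17.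

3. Step 18. Over-reduction may occur on the catalyst surface, either saturation of the C3=C4 double bond of the isocoumarin or hydrogenolysis of the benzylic C–OMe bond, before both benzyl ethers are gone. The fallback sets out from 24 and replaces hydrogenolysis by Lewis-acid dealkylation: BCl3 with pentamethylbenzene as benzyl-cation scavenger in CH2Cl2 at −78 °C for a short time should cleave the two aryl benzyl ethers while the methyl ethers survive. It arrives directly at target 25 and makes no new compound (F0).

**Further compounds**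
F1 | step 13 | methyl 5-(benzyloxy)-3-methoxy-2-(trimethylsilyl)benzoate | COC(=O)c1cc(OCc2ccccc2)cc(OC)c1[Si](C)(C)C
F2 | step 13 | methyl 5-(benzyloxy)-2-iodo-3-methoxybenzoate | COC(=O)c1cc(OCc2ccccc2)cc(OC)c1I
F3 | step 12 | 6-(benzyloxy)-5-ethenyl-8-methoxy-3-methyl-1H-isochromen-1-one | C=Cc1c(OCc3ccccc3)cc(OC)c2c(=O)oc(C)cc12
F0 | step 18 | none | none
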